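**Plan**

- Retrosynthesis: the two silyl ethers, the C1–H bond and the O3 ester C–O bond are cut back to a 1‑C‑(oxazol‑4‑yl) L‑fucal. Then the bond between C4 of the central oxazole and chain C1 is cut (Stille coupling), and last the CH2–C2 bond between the two oxazoles (Negishi coupling).
- Feature: with the side chain numbered from the oxazole‑bound carbinol (C1) to the methyl (C6), C1–C6 is 2‑deoxy‑L‑fucose. In the dihydropyran ring of L‑fucal the C1=C2 enol ether holds C1 at the ketone level and C2 as the later CH2, and the vinylic C1 can carry tin for bonding to C4 of the central oxazole.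
- Forward: L‑fucal is silylated (O3 TES, O4 TIPS) and stannylated at C1, and the 4‑bromo bis‑oxazole is made separately. After the Stille coupling, the sequence is hydration, O3 acylation, ring‑opening O5 silylation, ketone reduction and desilylation; no ring is built.
- Stereochemistry: C3 (S), C4 (R) and C5 (S) come unchanged from L‑fucal. C1 (R, 1,3‑syn to the C3 ester) is set by the (S)‑CBS catalyst in step 11.

Key step: step 7

Remark on the chemistry: the anomeric carbon of hemiketals 13 and 15 equilibrates through the open‑chain hydroxy ketone and is drawn without configuration; it is not a stereocentre of the target.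

**Route**

Step 1
Reactants: 1 3,4‑di‑O‑acetyl‑L‑fucal
Product: 2 L‑fucal
Conditions: K2CO3 (cat.), MeOH, rt
Reagents that add atoms: none
Why: Zemplén‑type transesterification with catalytic methoxide removes both acetates, while the base‑stable enol ether and the three stereocentres are untouched.

Step 2
Reactants: 2 L‑fucal
Product: 3 3‑O‑triethylsilyl‑L‑fucal
Conditions: TESCl (1.05 equiv), imidazole, DMF, −40 °C
Reagents that add atoms: triethylsilyl chloride, CC[Si](Cl)(CC)CC
Why: Kinetic regioselective silylation should favour the allylic equatorial 3‑OH over the axial 4‑OH flanked by the C5 methyl, as in the 3‑O‑monosilylation of galactal‑type cis‑diols.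

Step 3
Reactants: 3 3‑O‑triethylsilyl‑L‑fucal
Product: 4 3‑O‑triethylsilyl‑4‑O‑triisopropylsilyl‑L‑fucal
Conditions: TIPSOTf, 2,6‑lutidine, CH2Cl2, 0 °C to rt
Reagents that add atoms: triisopropylsilyl triflate, CC(C)[Si](OS(=O)(=O)C(F)(F)F)(C(C)C)C(C)C
Why: Silyl triflate silylation reaches the hindered axial 4‑OH, and the lutidine buffer keeps the TES ether and the enol ether intact.

Step 4
Reactants: 4 3‑O‑triethylsilyl‑4‑O‑triisopropylsilyl‑L‑fucal
Product: 6 1‑tributylstannyl‑3‑O‑triethylsilyl‑4‑O‑triisopropylsilyl‑L‑fucal, via 1‑lithio glycal 5 (not isolated)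
Conditions: t‑BuLi (pentane), THF, −78 to 0 °C; then Bu3SnCl, −78 °C to rt
Reagents that add atoms: tributyltin chloride, CCCC[Sn](Cl)(CCCC)CCCC
Why: C1 lithiation of a silyl‑protected glycal (deprotonation of the α‑alkoxyvinyl C–H) followed by a tin chloride quench should work because TES and TIPS ethers carry no acidic Si–CH3 protons; the stereocentres are remote from the carbanion.

Step 5
Reactants: 7 oxazol‑5‑ylmethanol
Product: 8 5‑(chloromethyl)oxazole
Conditions: SOCl2, CH2Cl2, 0 °C to rt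
Reagents that add atoms: thionyl chloride, O=S(Cl)Cl
Why: Deoxychlorination of a primary heteroarylmethyl alcohol through its chlorosulfite is a standard substitution.

Step 6
Reactants: 8 5‑(chloromethyl)oxazole; 9 2,4‑dibromooxazole
Product: 11 4‑bromo‑2‑(oxazol‑5‑ylmethyl)oxazole, via (oxazol‑5‑ylmethyl)zinc chloride 10 (not isolated)
Conditions: Zn dust, LiCl, THF, rt; then 9, Pd(PPh3)4 (5 mol%), THF, rt to 50 °C
Reagents that add atoms: none
Why: LiCl‑assisted zinc insertion into the benzylic‑type C–Cl bond and Negishi coupling should be C2‑selective, because zerovalent palladium inserts faster into the C2–Br bond flanked by O and N than into C4–Br, as known for 2,4‑dihalo‑1,3‑azoles.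

Step 7
Reactants: 6 1‑tributylstannyl‑3‑O‑triethylsilyl‑4‑O‑triisopropylsilyl‑L‑fucal; 11 4‑bromo‑2‑(oxazol‑5‑ylmethyl)oxazole
Product: 12 1‑C‑[2‑(oxazol‑5‑ylmethyl)oxazol‑4‑yl]‑3‑O‑triethylsilyl‑4‑O‑triisopropylsilyl‑L‑fucal
Conditions: Pd(PPh3)4 (10 mol%), CuI (20 mol%), degassed DMF, 80 °C
Reagents that add atoms: none
Why: Stille coupling: zerovalent palladium inserts into the C4–Br bond of 11, the C1 alkenyl group of 6 passes from tin to palladium (through an alkenylcopper formed with CuI, which also binds free PPh3), and reductive elimination forms the bond between C4 of the central oxazole and C1 of the glycal. The closest known reaction type is the palladium‑catalysed coupling of 1‑stannyl glycals with aryl and heteroaryl bromides to give C‑aryl glycals. No ring is closed and no stereocentre is formed; C3, C4 and C5 of the sugar are spectators. Cross‑coupling must outrun protodestannylation and glycal homocoupling, which the copper co‑catalyst, the anhydrous neutral medium and degassing should secure. Regiochemistry is fixed because 6 carries tin only at C1 and 11 a single bromine at C4; without base or fluoride the silyl ethers and the CH2 between the oxazoles are left alone.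

Step 8
Reactants: 12 1‑C‑[2‑(oxazol‑5‑ylmethyl)oxazol‑4‑yl]‑3‑O‑triethylsilyl‑4‑O‑triisopropylsilyl‑L‑fucal
Product: 13 2,6‑dideoxy‑1‑C‑[2‑(oxazol‑5‑ylmethyl)oxazol‑4‑yl]‑4‑O‑triisopropylsilyl‑L‑lyxo‑hexopyranose (hemiketal, 3‑OH free)
Conditions: aq. HCl (1 M), THF, 0 °C to rt
Reagents that add atoms: water, O
Why: Acid‑catalysed Markovnikov hydration of the enol ether (C2 protonation, water capture of the C1 oxocarbenium) gives the hemiketal, and the same aqueous acid hydrolyses the labile TES ether while the TIPS ether and C3–C5 stay as they are.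

Step 9
Reactants: 13 the hemiketal with free 3‑OH; 14 13‑methyltetradecanoic acid
Product: 15 2,6‑dideoxy‑3‑O‑(13‑methyltetradecanoyl)‑1‑C‑[2‑(oxazol‑5‑ylmethyl)oxazol‑4‑yl]‑4‑O‑triisopropylsilyl‑L‑lyxo‑hexopyranose (hemiketal)
Conditions: DCC, DMAP (cat.), CH2Cl2, 0 °C to rt
Reagents that add atoms: none
Why: Steglich esterification should acylate only the secondary equatorial 3‑OH, since the other free hydroxyl is a hindered tertiary hemiketal OH, O4 is silylated and O5 is tied up in the ring.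

Step 10
Reactants: 15 the 3‑O‑acyl hemiketal
Product: 16 1‑[2‑(oxazol‑5‑ylmethyl)oxazol‑4‑yl]‑1‑oxo‑5‑(triethylsilyloxy)‑4‑(triisopropylsilyloxy)hexan‑3‑yl 13‑methyltetradecanoate (open‑chain ketone, C3–C5 configured as in 2‑deoxy‑L‑fucose)
Conditions: TESCl, imidazole, DMF, 0 °C to rt
Reagents that add atoms: triethylsilyl chloride, CC[Si](Cl)(CC)CC
Why: Ring–chain tautomerism of the hemiketal exposes the secondary C5–OH of the keto form, which the moderately reactive chlorosilane should silylate faster than the tertiary anomeric OH (trapping of a lactol as its open‑chain silyloxy ketone), with a weak base chosen to spare the β‑acyloxy ketone.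

Step 11
Reactants: 16 the open‑chain ketone
Product: 17 (1R)‑1‑hydroxy‑1‑[2‑(oxazol‑5‑ylmethyl)oxazol‑4‑yl]‑5‑(triethylsilyloxy)‑4‑(triisopropylsilyloxy)hexan‑3‑yl 13‑methyltetradecanoate (1,3‑syn; C3–C5 as in 16)
Conditions: (S)‑2‑methyl‑CBS‑oxazaborolidine (1 equiv), BH3·SMe2, THF, −30 °C; MeOH quench
Reagents that add atoms: none
Why: Corey–Bakshi–Shibata reduction with the heteroaryl group as the large and the CH2 as the small substituent should give the (1R) carbinol, the same sense as acetophenone to (R)‑1‑phenylethanol with the (S) catalyst, and the low temperature spares the ester.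

Step 12
Reactants: 17 the (1R) alcohol bis‑silyl ether
Product: 18 (1R,3S,4R,5S)‑1,4,5‑trihydroxy‑1‑[2‑(oxazol‑5‑ylmethyl)oxazol‑4‑yl]hexan‑3‑yl 13‑methyltetradecanoate (CNP0177198.1)
Conditions: HF·pyridine, pyridine, THF, 0 °C to rt
Reagents that add atoms: none
Why: Fluoride‑driven Si–O cleavage in a buffered acidic medium removes the TES and TIPS ethers without the base‑induced acyl migration that would move the O3 ester, and no stereocentre is touched.

**Compound list**

1 | 3,4‑di‑O‑acetyl‑L‑fucal, (2S,3R,4S)‑2‑methyl‑3,4‑dihydro‑2H‑pyran‑3,4‑diyl diacetate | CC(=O)O[C@@H](C=CO1)[C@H](OC(C)=O)[C@@H]1C | starting material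
2 | L‑fucal | O[C@@H](C=CO1)[C@H](O)[C@@H]1C | intermediate
3 | 3‑O‑triethylsilyl‑L‑fucal | CC[Si](CC)(CC)O[C@@H](C=CO1)[C@H](O)[C@@H]1C | intermediate
4 | 3‑O‑triethylsilyl‑4‑O‑triisopropylsilyl‑L‑fucal | CC[Si](CC)(CC)O[C@@H](C=CO1)[C@H](O[Si](C(C)C)(C(C)C)C(C)C)[C@@H]1C | intermediate
5 | 1‑lithio‑3‑O‑triethylsilyl‑4‑O‑triisopropylsilyl‑L‑fucal | CC[Si](CC)(CC)O[C@@H](C=C(O1)[Li])[C@H](O[Si](C(C)C)(C(C)C)C(C)C)[C@@H]1C | intermediate
6 | 1‑tributylstannyl‑3‑O‑triethylsilyl‑4‑O‑triisopropylsilyl‑L‑fucal | CC[Si](CC)(CC)O[C@@H](C=C(O1)[Sn](CCCC)(CCCC)CCCC)[C@H](O[Si](C(C)C)(C(C)C)C(C)C)[C@@H]1C | intermediate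
7 | oxazol‑5‑ylmethanol | OCc1cnco1 | starting material
8 | 5‑(chloromethyl)oxazole | ClCc1cnco1 | intermediate
9 | 2,4‑dibromooxazole | Brc1coc(Br)n1 | starting material
10 | (oxazol‑5‑ylmethyl)zinc chloride | Cl[Zn]Cc1cnco1 | intermediate
11 | 4‑bromo‑2‑(oxazol‑5‑ylmethyl)oxazole | Brc1coc(Cc2cnco2)n1 | intermediate
12 | 1‑C‑[2‑(oxazol‑5‑ylmethyl)oxazol‑4‑yl]‑3‑O‑triethylsilyl‑4‑O‑triisopropylsilyl‑L‑fucal | CC[Si](CC)(CC)O[C@@H](C=C(O1)c2coc(Cc3cnco3)n2)[C@H](O[Si](C(C)C)(C(C)C)C(C)C)[C@@H]1C | intermediate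
13 | 2,6‑dideoxy‑1‑C‑[2‑(oxazol‑5‑ylmethyl)oxazol‑4‑yl]‑4‑O‑triisopropylsilyl‑L‑lyxo‑hexopyranose (hemiketal) | O[C@@H](CC(O)(O1)c2coc(Cc3cnco3)n2)[C@H](O[Si](C(C)C)(C(C)C)C(C)C)[C@@H]1C | intermediate
14 | 13‑methyltetradecanoic acid | CC(C)CCCCCCCCCCCC(=O)O | starting material
15 | 3‑O‑(13‑methyltetradecanoyl) derivative of hemiketal 13 | CC(C)CCCCCCCCCCCC(=O)O[C@@H](CC(O)(O1)c2coc(Cc3cnco3)n2)[C@H](O[Si](C(C)C)(C(C)C)C(C)C)[C@@H]1C | intermediate
16 | open‑chain C1 ketone, O3 ester, O4 TIPS, O5 TES | CC(C)CCCCCCCCCCCC(=O)O[C@@H](CC(=O)c1coc(Cc2cnco2)n1)[C@H](O[Si](C(C)C)(C(C)C)C(C)C)[C@H](C)O[Si](CC)(CC)CC | intermediate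
17 | (1R) alcohol, O3 ester, O4 TIPS, O5 TES | CC(C)CCCCCCCCCCCC(=O)O[C@@H](C[C@@H](O)c1coc(Cc2cnco2)n1)[C@H](O[Si](C(C)C)(C(C)C)C(C)C)[C@H](C)O[Si](CC)(CC)CC | intermediate
18 | (1R,3S,4R,5S)‑1,4,5‑trihydroxy‑1‑[2‑(oxazol‑5‑ylmethyl)oxazol‑4‑yl]hexan‑3‑yl 13‑methyltetradecanoate | CC(C)CCCCCCCCCCCC(=O)O[C@@H](C[C@@H](O)c1coc(Cc2cnco2)n1)[C@H](O)[C@H](C)O | target

**Count**

Total steps: 12. Longest linear sequence: 10 steps (steps 1–4 and 7–12, from 1); the bis‑oxazole arm is steps 5–6.

**Steps most likely to fail**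

Step 10. The hemiketal may be silylated at the anomeric oxygen without opening, or the opened β‑acyloxy ketone may lose its ester by base‑induced elimination. The fallback avoids trapping and sets out from 15. Asymmetric transfer hydrogenation with RuCl[(R,R)‑TsDPEN](p‑cymene) in HCO2H/Et3N would reduce the small equilibrium share of open ketone as it forms, giving (1R)‑1,5‑dihydroxy‑1‑[2‑(oxazol‑5‑ylmethyl)oxazol‑4‑yl]‑4‑(triisopropylsilyloxy)hexan‑3‑yl 13‑methyltetradecanoate F1. Desilylation with HF·pyridine then rejoins the route at 18.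

Step 11. Facial selectivity may be poor if the (S) catalyst is mismatched with the C3 stereocentre, and borane may bind to the oxazole nitrogens. The fallback sets out from 16 and uses inversion. Reduction with the enantiomeric (R)‑2‑methyl‑CBS‑oxazaborolidine and BH3·SMe2, then the matched case, should give the C1 epimer, (1S)‑1‑hydroxy‑1‑[2‑(oxazol‑5‑ylmethyl)oxazol‑4‑yl]‑5‑(triethylsilyloxy)‑4‑(triisopropylsilyloxy)hexan‑3‑yl 13‑methyltetradecanoate F2. Mitsunobu reaction with chloroacetic acid, PPh3 and DIAD would invert C1 to the (1R)‑chloroacetate of 17 F3. Thiourea with NaHCO3 in EtOH removes the chloroacetyl group in the presence of the fatty ester and returns to the route at 17.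

Step 8. Allylic loss of the O3 substituent (Ferrier‑type) or dehydration of the β‑hydroxy ketone may compete with hydration of the enol ether. The fallback sets out from 12 and replaces protonation by iodonium addition. N‑Iodosuccinimide in MeCN/H2O should give the 2‑iodo‑3‑O‑triethylsilyl hemiketal F4 (configuration at C2 immaterial). Radical deiodination with Bu3SnH and AIBN in toluene gives the 3‑O‑triethylsilyl‑2‑deoxy hemiketal F5. AcOH/THF/H2O then removes the TES ether and rejoins the route at 13.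

**Further compounds**

F1 | step 10 | (1R)‑1,5‑dihydroxy‑1‑[2‑(oxazol‑5‑ylmethyl)oxazol‑4‑yl]‑4‑(triisopropylsilyloxy)hexan‑3‑yl 13‑methyltetradecanoate | CC(C)CCCCCCCCCCCC(=O)O[C@@H](C[C@@H](O)c1coc(Cc2cnco2)n1)[C@H](O[Si](C(C)C)(C(C)C)C(C)C)[C@H](C)O
F2 | step 11 | (1S)‑1‑hydroxy‑1‑[2‑(oxazol‑5‑ylmethyl)oxazol‑4‑yl]‑5‑(triethylsilyloxy)‑4‑(triisopropylsilyloxy)hexan‑3‑yl 13‑methyltetradecanoate | CC(C)CCCCCCCCCCCC(=O)O[C@@H](C[C@H](O)c1coc(Cc2cnco2)n1)[C@H](O[Si](C(C)C)(C(C)C)C(C)C)[C@H](C)O[Si](CC)(CC)CC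
F3 | step 11 | (1R)‑chloroacetate of 17 | CC(C)CCCCCCCCCCCC(=O)O[C@@H](C[C@@H](OC(=O)CCl)c1coc(Cc2cnco2)n1)[C@H](O[Si](C(C)C)(C(C)C)C(C)C)[C@H](C)O[Si](CC)(CC)CC
F4 | step 8 | 2‑iodo‑3‑O‑triethylsilyl hemiketal | CC[Si](CC)(CC)O[C@@H](C(I)C(O)(O1)c2coc(Cc3cnco3)n2)[C@H](O[Si](C(C)C)(C(C)C)C(C)C)[C@@H]1C
F5 | step 8 | 3‑O‑triethylsilyl‑2‑deoxy hemiketal | CC[Si](CC)(CC)O[C@@H](CC(O)(O1)c2coc(Cc3cnco3)n2)[C@H](O[Si](C(C)C)(C(C)C)C(C)C)[C@@H]1C
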